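**Retrosynthetic overview**
1. Target ⇐ its 3-O-(4-methoxybenzyl) ether (oxidative ether cleavage) ⇐ bicyclic acid + (R)-4-methoxybenzyl glycidyl ether (carboxylate opens the epoxide, then O-2 acetylation).
2. Bicyclic acid ⇐ acyclic (Z)-dihydroxy dienoic acid by one cationic cascade using the bond set of the presumed biosynthesis (C1–C8a and C4a–C5), ending with the same 1,2-hydride shift, 1,2-methyl shift and proton loss.
3. Ring order: ring A (the carboxyl-bearing ring; ketene acetal onto a tertiary allyl cation) first, ring B (ring A alkene onto a second tertiary cation) second, in the same flask.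
4. Dihydroxy acid ⇐ (Z)-selective semihydrogenation ⇐ acetylide of (R)-3-methylhex-5-ynoic acid + a hydroxy methyl ketone.
5. Alkynoic acid ⇐ (R)-citronellic acid (source of all ring stereocentres); hydroxy ketone ⇐ 6-methylhept-5-en-2-one + a chloropropyl dioxolane.

Assumption: locants C1–C8a in the Why lines are those of the octahydronaphthalene acid made in step 6 (C1 carries CO2H, C2 the secondary methyl, C4a and C8a are the ring-fusion carbons, C5 carries the side chain). The tertiary carbinol centres made in steps 1 and 4 are mixtures; both are ionised in step 6, so they are left uncontrolled.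

Step 1
Reactants: 1 sulcatone (6-methylhept-5-en-2-one); 2 chloro ketal 2-(3-chloropropyl)-2-methyl-1,3-dioxolane
Product: 5 hydroxy ketone 6-hydroxy-6,10-dimethylundec-9-en-2-one (racemic), via alkylmagnesium chloride 3 (not isolated), via ketal alcohol 4 (not isolated)
Conditions: 2, Mg, THF, 45 °C; then 1, 0 → 23 °C; then 1 M HCl, THF, 23 °C
Reagents that add atoms: water (O)
Why: Grignard addition to the methyl ketone makes the tertiary carbinol that is later ionised at C5 (bearing methyl and the 4-methylpent-3-enyl chain), and dilute-acid acetal hydrolysis frees the second methyl ketone; the new centre is racemic and is destroyed in step 6.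

Step 2
Reactants: 6 (R)-citronellic acid
Product: 8 (3R)-3-methyl-6-oxohexanoic acid, via ozonide 7 (not isolated)
Conditions: O3, CH2Cl2, −78 °C; then Me2S, −78 → 23 °C
Reagents that add atoms: ozone ([O-][O+]=O)
Why: Criegee ozonolysis of the trisubstituted alkene with reductive work-up gives the aldehyde; the C3 stereocentre is not touched.

Step 3
Reactants: 8 (3R)-3-methyl-6-oxohexanoic acid
Product: 10 (3R)-3-methylhex-5-ynoic acid, via enol nonaflate 9 (not isolated)
Conditions: C4F9SO2F (1.3 equiv), phosphazene base P2-Et (3.3 equiv), DMF, −30 → 23 °C; 1 M HCl work-up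
Reagents that add atoms: none
Why: one-pot O-sulfonylation of the aldehyde enolate and E2 elimination of the alkenyl nonaflate by the same strong non-nucleophilic base converts CH2–CHO into C≡CH without changing the carbon count; the carboxylate is a poor partner for the sulfonyl fluoride and the stereocentre is not acidic.

Step 4
Reactants: 10 (3R)-3-methylhex-5-ynoic acid; 5 hydroxy ketone
Product: 12 (3R)-7,11-dihydroxy-3,7,11,15-tetramethylhexadec-14-en-5-ynoic acid (epimers at C7 and C11), via dilithio alkynoate 11 (not isolated)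
Conditions: 10, LiN(iPr)2 (3.2 equiv), THF, −78 °C; CeCl3 (1.5 equiv); then 5 (0.9 equiv), −78 → 0 °C; aq HCl to pH 3
Reagents that add atoms: none
Why: 1,2-addition of a cerium-modified lithium acetylide to the methyl ketone assembles the C20 chain (carboxylate and alkoxide are spectators, CeCl3 suppresses enolisation and reopens the hemiketal alkoxide of 5); the new carbinol centre forms unselectively and does not matter.

Step 5
Reactants: 12 dihydroxy alkynoic acid
Product: 13 (3R,5Z)-7,11-dihydroxy-3,7,11,15-tetramethylhexadeca-5,14-dienoic acid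
Conditions: H2 (1 atm), Pd/CaCO3 poisoned with Pb(OAc)2, quinoline, EtOAc, 23 °C
Reagents that add atoms: none
Why: Lindlar semihydrogenation delivers H2 syn and gives only the (Z)-alkene, the geometry that lets the later allyl cation close to a cyclohexene; the trisubstituted alkene is inert.

Step 6
Reactants: 13 (Z)-dihydroxy dienoic acid
Product: 17 (1S,2R,4aR,8aR)-2,4a,8a-trimethyl-5-(4-methylpent-3-en-1-yl)-1,2,3,4,4a,7,8,8a-octahydronaphthalene-1-carboxylic acid, via persilylated ketene acetal 14 (not isolated), via monocyclic silyl ester 15 (not isolated), via bicyclic silyl ester 16 (not isolated)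
Conditions: LiN(iPr)2 (4.4 equiv), THF, −78 → 0 °C; Me3SiCl (5 equiv); evaporate, CH2Cl2, filter; 2,6-di-tert-butyl-4-methylpyridine (1.5 equiv), Me3SiOTf (0.1 equiv), −78 °C; then Me3SiOTf (1.2 equiv), −78 → −20 °C; aq NaHCO3, then pH 3
Reagents that add atoms: none
Why: Proposed new method: catalytic Me3SiOTf ionises only the tertiary allylic silyl ether, and the tertiary end of the (Z)-allyl cation is trapped by the ketene bis(silyl) acetal in a chair-like six-membered transition state (C2 methyl and the acetal carbon equatorial, hence 1,2-trans; the small methyl axial at C8a, hence cis to the carboxyl), so the citronellic stereocentre sets C1 and C8a as ring A closes; stoichiometric Me3SiOTf then ionises the remaining tertiary silyl ether, the C5 cation is attacked by the ring A cis-alkene at C4a on the face of the tether (cis fusion, ring B), the secondary C4 cation is quenched by 1,2-hydride shift from C4a, the C5 methyl lying axial and syn to the C8a methyl shifts to C4a (cis-dimethyl fusion), and the hindered pyridine takes the proton from C6 so that no free acid meets the 1,5-diene; the closest known chemistry is the SN1 alkylation of silyl ketene acetals by allylic and tertiary ethers under silyl triflate, tertiary-carbinol-initiated cation–olefin cyclisation, and the acid-triggered 1,2-hydride/1,2-methyl shift cascades of drimane cations, and these hydride and methyl shifts are the ones that end the presumed biosynthesis.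

Step 7
Reactants: 17 bicyclic acid; 18 (R)-4-methoxybenzyl glycidyl ether
Product: 20 (2S)-2-acetoxy-3-[(4-methoxybenzyl)oxy]propyl (1S,2R,4aR,8aR)-2,4a,8a-trimethyl-5-(4-methylpent-3-en-1-yl)-1,2,3,4,4a,7,8,8a-octahydronaphthalene-1-carboxylate, via hydroxy ester 19 (not isolated)
Conditions: 18 (1.5 equiv), Bu4NBr (10 mol%), toluene, 90 °C; then Ac2O, pyridine, DMAP (cat.), 0 → 23 °C
Reagents that add atoms: acetic anhydride (CC(=O)OC(C)=O)
Why: the carboxylate opens the terminal epoxide at CH2 (SN2, the glycidyl stereocentre is not touched, so (R)-18 gives the sn-1 ester), which esterifies the neopentyl-type acid by O-alkylation instead of acyl substitution; acetylation of the secondary alcohol in the same flask fixes the 1,2-diacyl pattern before acyl migration can start.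

Step 8
Reactants: 20 protected diacylglycerol
Product: 21 (2S)-2-acetoxy-3-hydroxypropyl (1S,2R,4aR,8aR)-2,4a,8a-trimethyl-5-(4-methylpent-3-en-1-yl)-1,2,3,4,4a,7,8,8a-octahydronaphthalene-1-carboxylate (target)
Conditions: DDQ (1.3 equiv), CH2Cl2–pH 7 phosphate buffer (10:1), 0 °C; fast chromatography on boric-acid-treated silica
Reagents that add atoms: none
Why: oxidative cleavage of the 4-methoxybenzyl ether by DDQ runs under neutral buffered conditions that leave the trisubstituted alkenes alone and avoid the acid or base catalysis that moves the acetyl group from O-2 to O-3.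

**Compound list**
1 | 6-methylhept-5-en-2-one (sulcatone) | CC(=O)CCC=C(C)C | starting material
2 | 2-(3-chloropropyl)-2-methyl-1,3-dioxolane | CC1(CCCCl)OCCO1 | starting material
3 | [3-(2-methyl-1,3-dioxolan-2-yl)propyl]magnesium chloride | CC1(CCC[Mg]Cl)OCCO1 | intermediate
4 | 2,6-dimethyl-9-(2-methyl-1,3-dioxolan-2-yl)non-2-en-6-ol (racemic) | CC1(CCCC(C)(O)CCC=C(C)C)OCCO1 | intermediate
5 | 6-hydroxy-6,10-dimethylundec-9-en-2-one (racemic) | CC(=O)CCCC(C)(O)CCC=C(C)C | intermediate
6 | (3R)-3,7-dimethyloct-6-enoic acid ((R)-citronellic acid) | OC(=O)C[C@H](C)CCC=C(C)C | starting material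
7 | (3R)-5-(5,5-dimethyl-1,2,4-trioxolan-3-yl)-3-methylpentanoic acid | OC(=O)C[C@H](C)CCC1OOC(C)(C)O1 | intermediate
8 | (3R)-3-methyl-6-oxohexanoic acid | OC(=O)C[C@H](C)CCC=O | intermediate
9 | (3R)-3-methyl-6-{[(nonafluorobutyl)sulfonyl]oxy}hex-5-enoic acid (E/Z mixture) | OC(=O)C[C@H](C)CC=COS(=O)(=O)C(F)(F)C(F)(F)C(F)(F)C(F)(F)F | intermediate
10 | (3R)-3-methylhex-5-ynoic acid | OC(=O)C[C@H](C)CC#C | intermediate
11 | lithium (3R)-6-lithio-3-methylhex-5-ynoate | [Li]OC(=O)C[C@H](C)CC#C[Li] | intermediate
12 | (3R)-7,11-dihydroxy-3,7,11,15-tetramethylhexadec-14-en-5-ynoic acid (epimers at C7, C11) | OC(=O)C[C@H](C)CC#CC(C)(O)CCCC(C)(O)CCC=C(C)C | intermediate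
13 | (3R,5Z)-7,11-dihydroxy-3,7,11,15-tetramethylhexadeca-5,14-dienoic acid (epimers at C7, C11) | OC(=O)C[C@H](C)C/C=C\C(C)(O)CCCC(C)(O)CCC=C(C)C | intermediate
14 | (3R,5Z)-3,7,11,15-tetramethyl-1,1,7,11-tetrakis(trimethylsilyloxy)hexadeca-1,5,14-triene | C[Si](C)(C)OC(O[Si](C)(C)C)=C[C@H](C)C/C=C\C(C)(O[Si](C)(C)C)CCCC(C)(O[Si](C)(C)C)CCC=C(C)C | intermediate
15 | trimethylsilyl (1S,2S,6R)-2-[4,8-dimethyl-4-(trimethylsilyloxy)non-7-en-1-yl]-2,6-dimethylcyclohex-3-ene-1-carboxylate | C[Si](C)(C)OC(=O)[C@H]1[C@H](C)CC=C[C@]1(C)CCCC(C)(O[Si](C)(C)C)CCC=C(C)C | intermediate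
16 | trimethylsilyl (1S,2R,4aR,8aR)-2,4a,8a-trimethyl-5-(4-methylpent-3-en-1-yl)-1,2,3,4,4a,7,8,8a-octahydronaphthalene-1-carboxylate | C[Si](C)(C)OC(=O)[C@H]1[C@H](C)CC[C@]2(C)C(CCC=C(C)C)=CCC[C@]12C | intermediate
17 | (1S,2R,4aR,8aR)-2,4a,8a-trimethyl-5-(4-methylpent-3-en-1-yl)-1,2,3,4,4a,7,8,8a-octahydronaphthalene-1-carboxylic acid | OC(=O)[C@H]1[C@H](C)CC[C@]2(C)C(CCC=C(C)C)=CCC[C@]12C | intermediate
18 | (2R)-2-{[(4-methoxybenzyl)oxy]methyl}oxirane | COc1ccc(COC[C@H]2CO2)cc1 | starting material
19 | (2S)-2-hydroxy-3-[(4-methoxybenzyl)oxy]propyl ester of 17 | COc1ccc(COC[C@H](O)COC(=O)[C@H]2[C@H](C)CC[C@]3(C)C(CCC=C(C)C)=CCC[C@]23C)cc1 | intermediate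
20 | (2S)-2-acetoxy-3-[(4-methoxybenzyl)oxy]propyl ester of 17 | COc1ccc(COC[C@H](OC(C)=O)COC(=O)[C@H]2[C@H](C)CC[C@]3(C)C(CCC=C(C)C)=CCC[C@]23C)cc1 | intermediate
21 | (2S)-2-acetoxy-3-hydroxypropyl (1S,2R,4aR,8aR)-2,4a,8a-trimethyl-5-(4-methylpent-3-en-1-yl)-1,2,3,4,4a,7,8,8a-octahydronaphthalene-1-carboxylate (1-O-acyl-2-O-acetyl-sn-glycerol) | CC(=O)O[C@@H](CO)COC(=O)[C@H]1[C@H](C)CC[C@]2(C)C(CCC=C(C)C)=CCC[C@]12C | target

**Count and risks**
Total: 8 steps. Longest linear sequence: 7 steps (6 → 21, steps 2 to 8); step 1 is a one-step side branch.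

Most likely to fail:

(a) Step 6. Four things can go wrong in the cascade:
- the tertiary C5 cation can lose a proton before it reaches the ring A alkene;
- the 4-methylpent-3-enyl group can shift in place of the methyl, or the methyl can arrive trans to the C8a methyl;
- the last proton can leave from the side chain instead of C6;
- ring A can close with the long chain axial, giving the C8a epimer.

Reversible lactone trapping of the C4a cation by the silyl ester is also possible. The fallback makes ring B from an oxocarbenium ion and puts the side chain on afterwards; it sets out from 3 and 10 and returns at 17. The organomagnesium 3 is acylated with N-methoxy-N-methylacetamide to 5-(2-methyl-1,3-dioxolan-2-yl)pentan-2-one F1. The dianion 11 adds to it as in step 4 to give (3R)-7-hydroxy-3,7-dimethyl-10-(2-methyl-1,3-dioxolan-2-yl)dec-5-ynoic acid F2, and semihydrogenation as in step 5 gives the (5Z)-enoic acid F3. Silylation and Me3SiOTf as in step 6 close ring A and then open the dioxolane to an oxocarbenium ion, which the ring A alkene attacks. After the hydride shift only the methyl group is placed for the semipinacol shift, and aqueous work-up gives the keto acid (1S,2R,4aS,8aR)-2,4a,8a-trimethyl-5-oxodecahydronaphthalene-1-carboxylic acid F4. KN(SiMe3)2 and PhNTf2 give the only possible enol triflate F5. Fe(acac)3-catalysed coupling with 4-methylpent-3-enylmagnesium bromide then installs the side chain with the ring B double bond fixed in place, giving 17.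

(b) Step 3. The free carboxylate may consume the sulfonyl fluoride, and the strong base can isomerise the terminal alkyne to an allene. The fallback removes one carbon and adds it back; it sets out from 8 and returns at 10. Me3SiCl, Et3N and NaI convert 8 into the silyl enol ether silyl ester trimethylsilyl (3R)-3-methyl-6-(trimethylsilyloxy)hex-5-enoate F6. Ozonolysis with Me2S work-up cuts the enol ether to (3R)-3-methyl-5-oxopentanoic acid F7. Ohira–Bestmann alkynylation (dimethyl (1-diazo-2-oxopropyl)phosphonate, K2CO3, MeOH) gives 10.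

(c) Step 8. The 2-acetyl group can move to O-3 during ether cleavage or chromatography, giving the 1,3-diacylglycerol. The fallback builds the 2-acetate last through an orthoester and avoids the benzyl ether; it sets out from 17 and returns at 21. Cs2CO3 and (S)-solketal tosylate in DMF alkylate the carboxylate to the acetonide ester [(4S)-2,2-dimethyl-1,3-dioxolan-4-yl]methyl ester of 17 F8. Mild acidolysis (acidic resin, MeOH) gives the (2S)-2,3-dihydroxypropyl ester F9. Trimethyl orthoacetate with pyridinium tosylate gives the cyclic orthoester F10, and its hydrolysis in aqueous acetic acid opens toward the secondary acetate 21.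

**Further compounds**
F1 | step 6 | 5-(2-methyl-1,3-dioxolan-2-yl)pentan-2-one | CC(=O)CCCC1(C)OCCO1
F2 | step 6 | (3R)-7-hydroxy-3,7-dimethyl-10-(2-methyl-1,3-dioxolan-2-yl)dec-5-ynoic acid (epimers at C7) | OC(=O)C[C@H](C)CC#CC(C)(O)CCCC1(C)OCCO1
F3 | step 6 | (3R,5Z)-7-hydroxy-3,7-dimethyl-10-(2-methyl-1,3-dioxolan-2-yl)dec-5-enoic acid (epimers at C7) | OC(=O)C[C@H](C)C/C=C\C(C)(O)CCCC1(C)OCCO1
F4 | step 6 | (1S,2R,4aS,8aR)-2,4a,8a-trimethyl-5-oxodecahydronaphthalene-1-carboxylic acid | OC(=O)[C@H]1[C@H](C)CC[C@]2(C)C(=O)CCC[C@]12C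
F5 | step 6 | (1S,2R,4aS,8aR)-2,4a,8a-trimethyl-5-{[(trifluoromethyl)sulfonyl]oxy}-1,2,3,4,4a,7,8,8a-octahydronaphthalene-1-carboxylic acid | OC(=O)[C@H]1[C@H](C)CC[C@]2(C)C(OS(=O)(=O)C(F)(F)F)=CCC[C@]12C
F6 | step 3 | trimethylsilyl (3R)-3-methyl-6-(trimethylsilyloxy)hex-5-enoate (E/Z mixture) | C[Si](C)(C)OC(=O)C[C@H](C)CC=CO[Si](C)(C)C
F7 | step 3 | (3R)-3-methyl-5-oxopentanoic acid | OC(=O)C[C@H](C)CC=O
F8 | step 8 | [(4S)-2,2-dimethyl-1,3-dioxolan-4-yl]methyl (1S,2R,4aR,8aR)-2,4a,8a-trimethyl-5-(4-methylpent-3-en-1-yl)-1,2,3,4,4a,7,8,8a-octahydronaphthalene-1-carboxylate | CC1(C)OC[C@@H](COC(=O)[C@H]2[C@H](C)CC[C@]3(C)C(CCC=C(C)C)=CCC[C@]23C)O1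
F9 | step 8 | (2S)-2,3-dihydroxypropyl (1S,2R,4aR,8aR)-2,4a,8a-trimethyl-5-(4-methylpent-3-en-1-yl)-1,2,3,4,4a,7,8,8a-octahydronaphthalene-1-carboxylate | OC[C@H](O)COC(=O)[C@H]1[C@H](C)CC[C@]2(C)C(CCC=C(C)C)=CCC[C@]12C
F10 | step 8 | (2-methoxy-2-methyl-1,3-dioxolan-4-yl)methyl ester of 17 (glycerol centre as in F9, orthoester carbon as a mixture) | COC1(C)OC[C@@H](COC(=O)[C@H]2[C@H](C)CC[C@]3(C)C(CCC=C(C)C)=CCC[C@]23C)O1
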